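The route rests on a (3+3) disconnection of pyran ring C into an aryl ketone enol (O1–C2–C3) and a 2-bromo-4-hydroxybenzhydrol (C4–C4a–C8a). Because the 7-OH of ring A is para to C4a, C4 can be unmasked as a para-quinone methide: a chiral phosphoric acid steers the decarboxylative addition of a β-keto acid to it (C3–C4 bond, C4 stereocentre), and in the same flask CuI joins the enolate oxygen to C8a (O1–C8a bond). The resulting 2,4-diaryl-4H-chromene relays C4 to C2 and C3 by hydroboration anti to the 4-aryl group, and hydrogenolysis frees the phenols.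

Key step: step 6

Remarks on the chemistry:
- Flavan numbering is used (O1, C2, C3, C4, C4a, C5–C8, C8a). Ring A is the benzo ring, ring B the 2-aryl group, ring C the pyran ring and ring D the 4-aryl group.
- The phosphoric acid, 3,3'-bis(2,4,6-triisopropylphenyl)-1,1'-binaphthyl-2,2'-diyl hydrogen phosphate (TRIP), is used as the enantiomer that delivers the (R)-ketone 14.
- The C4 descriptor reads R in 13 and 14, S in 15, 16 and 17, and R in 18. This is only a change in CIP ranking; the spatial arrangement at C4 is the same throughout.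

Step 1
Reactants: 1 2-methoxybenzene-1,3-diol
Product: 2 1,3-bis(benzyloxy)-2-methoxybenzene
Conditions: BnBr (2.2 equiv), K2CO3, DMF, 60 °C
Reagents that add atoms: benzyl bromide, BrCc1ccccc1
Why: Williamson ether synthesis, in which both phenoxides displace bromide by SN2 and the benzyl groups can later be removed by hydrogenolysis without touching the methyl ether.

Step 2
Reactants: 2 1,3-bis(benzyloxy)-2-methoxybenzene
Product: 3 1,3-bis(benzyloxy)-4-bromo-2-methoxybenzene
Conditions: NBS (1.0 equiv), MeCN, 0 °C
Reagents that add atoms: N-bromosuccinimide, O=C1CCC(=O)N1Br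
Why: Electrophilic aromatic bromination, which should go to C4 (equivalent to C6) because it is ortho to one benzyloxy group and para to the other, whereas C5 is meta to both.

Step 3
Reactants: 3 1,3-bis(benzyloxy)-4-bromo-2-methoxybenzene, 4 2-bromo-4-hydroxybenzaldehyde
Product: 7 rac-[2,4-bis(benzyloxy)-3-methoxyphenyl](2-bromo-4-hydroxyphenyl)methanol, via aryllithium 5 (not isolated), via sodium phenoxide 6 (not isolated)
Conditions: 3, n-BuLi, THF, −78 °C; 4, NaH, THF, 0 °C; combine at −78 °C → 0 °C; aq. NH4Cl
Reagents that add atoms: none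
Why: Bromine–lithium exchange and 1,2-addition of the aryllithium to the aldehyde, with the phenol masked as its sodium salt so that it does not quench the nucleophile; the carbinol centre is racemic and is erased when C4 becomes the methide carbon in step 6.

Step 4
Reactants: 8 1-(3,4-dihydroxyphenyl)ethanone
Product: 9 1-[3,4-bis(benzyloxy)phenyl]ethanone
Conditions: BnBr (2.2 equiv), K2CO3, DMF, 60 °C
Reagents that add atoms: benzyl bromide, BrCc1ccccc1
Why: Williamson ether synthesis on the catechol, giving benzyl ethers that survive base, borane and copper and leave in the last step.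

Step 5
Reactants: 9 1-[3,4-bis(benzyloxy)phenyl]ethanone
Product: 11 3-[3,4-bis(benzyloxy)phenyl]-3-oxopropanoic acid, via lithium enolate 10 (not isolated)
Conditions: LiN(SiMe3)2 (1.1 equiv), THF, −78 °C; CO2 (excess); cold 1 M HCl
Reagents that add atoms: carbon dioxide, O=C=O
Why: Carboxylation of the kinetic lithium enolate of a methyl ketone with CO2, with the β-keto acid kept cold and used promptly because it decarboxylates on warming.

Step 6
Reactants: 7 rac-[2,4-bis(benzyloxy)-3-methoxyphenyl](2-bromo-4-hydroxyphenyl)methanol, 11 3-[3,4-bis(benzyloxy)phenyl]-3-oxopropanoic acid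
Product: 15 (S)-4-[2,4-bis(benzyloxy)-3-methoxyphenyl]-2-[3,4-bis(benzyloxy)phenyl]-4H-chromen-7-ol, via para-quinone methide 12 (not isolated), via adduct acid 13 (not isolated), via bromo ketone 14 (not isolated)
Conditions: TRIP (10 mol%, the antipode that furnishes the (R)-ketone 14), 11 (1.5 equiv), toluene (0.02 M), slow addition of 7, 0 °C → 40 °C; then Cs2CO3 (3 equiv), CuI (20 mol%), 1,10-phenanthroline (40 mol%), DMF, 80 °C
Reagents that add atoms: none
Why: Proposed new method: the phosphoric acid ionises 7 to the para-quinone methide 12, binds its quinoid oxygen through P–OH and the enol of 11 through P=O, and so delivers C3 to one face of C4 (1,6-addition); 13 then loses CO2 to give 14, and after addition of base CuI inserts into the C8a–Br bond and couples it with the enolate oxygen. The closest known reaction types are the phosphoric-acid-catalysed addition of enolised 1,3-dicarbonyl compounds to quinone methides formed in situ from hydroxybenzhydrols and the CuI-catalysed domino C-benzylation/O-arylation of 1,3-dicarbonyls with 2-bromobenzyl bromides; their union on one substrate in one flask has not been shown. Ring C closes by a six-membered intramolecular C(sp2)–O coupling of the (Z)-enolate oxygen, the only mode open because C-arylation would need a four-membered ring. C4 is the only new stereocentre and is set by the catalyst during C3–C4 bond formation, the free 7-OH of ring A being its hydrogen-bond handle and the unlike aryl groups on the methide carbon (2-bromo ring A against trioxygenated ring D) giving it two faces to tell apart. The step needs C- rather than O-alkylation of the enol (soft methide carbon, irreversible decarboxylation), addition faster than Friedel–Crafts attack of a second molecule of 7 (excess 11, high dilution) and enolate O-arylation faster than intermolecular phenoxide arylation (ring size and dilution).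

Step 7
Reactants: 15 (S)-4-[2,4-bis(benzyloxy)-3-methoxyphenyl]-2-[3,4-bis(benzyloxy)phenyl]-4H-chromen-7-ol
Product: 17 (2R,3S,4S)-4-[2,4-bis(benzyloxy)-3-methoxyphenyl]-2-[3,4-bis(benzyloxy)phenyl]-3,4-dihydro-2H-chromene-3,7-diol, via C3-borane 16 (not isolated)
Conditions: BH3·THF (4 equiv), THF, 0 °C → rt; then NaOH, H2O2, 0 °C
Reagents that add atoms: hydrogen peroxide, OO
Why: Hydroboration–oxidation of a cyclic enol ether, in which boron goes to C3 (the electron-rich β-carbon, remote from ring B) and H to C2 in a syn addition from the face opposite the 4-aryl group, so that after oxidation with retention the 3-OH is trans to both aryl groups and C2 and C3 are set by C4.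

Step 8
Reactants: 17 (2R,3S,4S)-4-[2,4-bis(benzyloxy)-3-methoxyphenyl]-2-[3,4-bis(benzyloxy)phenyl]-3,4-dihydro-2H-chromene-3,7-diol
Product: 18 (2R,3S,4R)-4-(2,4-dihydroxy-3-methoxyphenyl)-2-(3,4-dihydroxyphenyl)-3,4-dihydro-2H-chromene-3,7-diol
Conditions: H2 (1 atm), Pd(OH)2/C, THF/MeOH, rt
Reagents that add atoms: none
Why: Hydrogenolysis of the four benzyl aryl ethers under neutral conditions, which should leave the methyl ether, the cyclic C2–O1 bond and the three stereocentres untouched.

Compound list
1 | 2-methoxybenzene-1,3-diol | COc1c(O)cccc1O | starting material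
2 | 1,3-bis(benzyloxy)-2-methoxybenzene | COc1c(OCc2ccccc2)cccc1OCc1ccccc1 | intermediate
3 | 1,3-bis(benzyloxy)-4-bromo-2-methoxybenzene | COc1c(OCc2ccccc2)ccc(Br)c1OCc1ccccc1 | intermediate
4 | 2-bromo-4-hydroxybenzaldehyde | O=Cc1ccc(O)cc1Br | starting material
5 | [2,4-bis(benzyloxy)-3-methoxyphenyl]lithium (formed in the flask) | [Li]c1ccc(OCc2ccccc2)c(OC)c1OCc1ccccc1 | intermediate
6 | sodium 3-bromo-4-formylphenolate (formed in the flask) | [Na+].[O-]c1ccc(C=O)c(Br)c1 | intermediate
7 | rac-[2,4-bis(benzyloxy)-3-methoxyphenyl](2-bromo-4-hydroxyphenyl)methanol (carbinol centre undefined) | COc1c(OCc2ccccc2)ccc(C(O)c2ccc(O)cc2Br)c1OCc1ccccc1 | intermediate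
8 | 1-(3,4-dihydroxyphenyl)ethanone | CC(=O)c1ccc(O)c(O)c1 | starting material
9 | 1-[3,4-bis(benzyloxy)phenyl]ethanone | CC(=O)c1ccc(OCc2ccccc2)c(OCc2ccccc2)c1 | intermediate
10 | lithium 1-[3,4-bis(benzyloxy)phenyl]ethen-1-olate (formed in the flask) | [Li+].C=C([O-])c1ccc(OCc2ccccc2)c(OCc2ccccc2)c1 | intermediate
11 | 3-[3,4-bis(benzyloxy)phenyl]-3-oxopropanoic acid | OC(=O)CC(=O)c1ccc(OCc2ccccc2)c(OCc2ccccc2)c1 | intermediate
12 | 4-{[2,4-bis(benzyloxy)-3-methoxyphenyl]methylidene}-3-bromocyclohexa-2,5-dien-1-one (formed in the flask; alkene geometry not defined) | COc1c(OCc2ccccc2)ccc(C=C2C=CC(=O)C=C2Br)c1OCc1ccccc1 | intermediate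
13 | 2-{(R)-[2,4-bis(benzyloxy)-3-methoxyphenyl](2-bromo-4-hydroxyphenyl)methyl}-3-[3,4-bis(benzyloxy)phenyl]-3-oxopropanoic acid (formed in the flask; mixture at C2 of the acid) | COc1c(OCc2ccccc2)ccc([C@@H](C(C(=O)O)C(=O)c2ccc(OCc3ccccc3)c(OCc3ccccc3)c2)c2ccc(O)cc2Br)c1OCc1ccccc1 | intermediate
14 | (R)-3-[2,4-bis(benzyloxy)-3-methoxyphenyl]-1-[3,4-bis(benzyloxy)phenyl]-3-(2-bromo-4-hydroxyphenyl)propan-1-one (formed in the flask) | COc1c(OCc2ccccc2)ccc([C@@H](CC(=O)c2ccc(OCc3ccccc3)c(OCc3ccccc3)c2)c2ccc(O)cc2Br)c1OCc1ccccc1 | intermediate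
15 | (S)-4-[2,4-bis(benzyloxy)-3-methoxyphenyl]-2-[3,4-bis(benzyloxy)phenyl]-4H-chromen-7-ol | COc1c(OCc2ccccc2)ccc([C@@H]2c3ccc(O)cc3OC(c3ccc(OCc4ccccc4)c(OCc4ccccc4)c3)=C2)c1OCc1ccccc1 | intermediate
16 | (2S,3S,4S)-3-boranyl analogue of 17, BH2 in place of the 3-OH, 2,3-trans-3,4-trans (formed in the flask; the 7-OH is held as its borate under the conditions) | COc1c(OCc2ccccc2)ccc([C@@H]2c3ccc(O)cc3O[C@H](c3ccc(OCc4ccccc4)c(OCc4ccccc4)c3)[C@H]2B)c1OCc1ccccc1 | intermediate
17 | (2R,3S,4S)-4-[2,4-bis(benzyloxy)-3-methoxyphenyl]-2-[3,4-bis(benzyloxy)phenyl]-3,4-dihydro-2H-chromene-3,7-diol | COc1c(OCc2ccccc2)ccc([C@@H]2c3ccc(O)cc3O[C@H](c3ccc(OCc4ccccc4)c(OCc4ccccc4)c3)[C@H]2O)c1OCc1ccccc1 | intermediate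
18 | (2R,3S,4R)-4-(2,4-dihydroxy-3-methoxyphenyl)-2-(3,4-dihydroxyphenyl)-3,4-dihydro-2H-chromene-3,7-diol | COc1c(O)ccc([C@@H]2c3ccc(O)cc3O[C@H](c3ccc(O)c(O)c3)[C@H]2O)c1O | target

Total step count: 8. Longest linear sequence: 6 steps (steps 1, 2, 3, 6, 7 and 8).

Steps most likely to fail

Step 6 (Proposed new method). Three processes could defeat it. The carboxylic acid 11 could itself catalyse a racemic background addition. Friedel–Crafts oligomerisation of the electron-rich benzhydrol could outrun the enol. Under base and heat the double bond of the 4H-chromene could migrate, or the free phenoxide could be arylated intermolecularly. The fallback uses known chemistry only, sets C4 by a rhodium-catalysed conjugate arylation and closes the ring in a separate step. It sets out from 4, 9 and 3. Acid-catalysed Claisen–Schmidt condensation of 4 with 9 (SOCl2, EtOH, rt) should give (E)-1-[3,4-bis(benzyloxy)phenyl]-3-(2-bromo-4-hydroxyphenyl)prop-2-en-1-one F1. Lithiation of 3 (n-BuLi, THF, −78 °C), then B(OMe)3 and aqueous acid, should give [2,4-bis(benzyloxy)-3-methoxyphenyl]boronic acid F2. Hayashi–Miyaura addition of F2 to F1 with Rh(acac)(C2H4)2 and the antipode of BINAP that leads to the (R)-ketone (dioxane/H2O, 90 °C) should give 14, now isolated. The route is rejoined at 14, which is cyclised to 15 with CuI, 1,10-phenanthroline and Cs2CO3 alone.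

Step 7. The C3-borane carries an aryloxy group on C2, so β-elimination with opening of ring C could compete, and borane could add in part from the face of the 4-aryl group. The fallback sets out from 15. Dihydroxylation with OsO4 (cat.) and N-methylmorpholine N-oxide (acetone/H2O), anti to ring D, should give (2R,3S,4S)-4-[2,4-bis(benzyloxy)-3-methoxyphenyl]-2-[3,4-bis(benzyloxy)phenyl]-3,4-dihydro-2H-chromene-2,3,7-triol F3. Ionic reduction of its C2 hemiketal (Et3SiH, BF3·OEt2, CH2Cl2, −78 → −30 °C), with axial hydride delivery to the C2 oxocarbenium ion placing ring B equatorial, should return to the route at 17.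

Step 3. The sodium phenoxide of the aldehyde may be poorly soluble and poorly electrophilic, so addition could stall and the aryllithium could be lost by proton transfer or by anion translocation to its benzylic ether. The fallback sets out from 4. Silylation (TBSCl, imidazole, DMF) should give 2-bromo-4-[(tert-butyldimethylsilyl)oxy]benzaldehyde F4. Addition of aryllithium 5 (from 3, n-BuLi, THF, −78 °C) should give rac-[2,4-bis(benzyloxy)-3-methoxyphenyl]{2-bromo-4-[(tert-butyldimethylsilyl)oxy]phenyl}methanol F5. Desilylation (Bu4NF, THF, 0 °C) should return to the route at 7.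

Further compounds
F1 | step 6 | (E)-1-[3,4-bis(benzyloxy)phenyl]-3-(2-bromo-4-hydroxyphenyl)prop-2-en-1-one | O=C(/C=C/c1ccc(O)cc1Br)c1ccc(OCc2ccccc2)c(OCc2ccccc2)c1
F2 | step 6 | [2,4-bis(benzyloxy)-3-methoxyphenyl]boronic acid | COc1c(OCc2ccccc2)ccc(B(O)O)c1OCc1ccccc1
F3 | step 7 | (2R,3S,4S)-4-[2,4-bis(benzyloxy)-3-methoxyphenyl]-2-[3,4-bis(benzyloxy)phenyl]-3,4-dihydro-2H-chromene-2,3,7-triol | COc1c(OCc2ccccc2)ccc([C@@H]2c3ccc(O)cc3O[C@](O)(c3ccc(OCc4ccccc4)c(OCc4ccccc4)c3)[C@H]2O)c1OCc1ccccc1
F4 | step 3 | 2-bromo-4-[(tert-butyldimethylsilyl)oxy]benzaldehyde | CC(C)(C)[Si](C)(C)Oc1ccc(C=O)c(Br)c1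
F5 | step 3 | rac-[2,4-bis(benzyloxy)-3-methoxyphenyl]{2-bromo-4-[(tert-butyldimethylsilyl)oxy]phenyl}methanol | COc1c(OCc2ccccc2)ccc(C(O)c2ccc(O[Si](C)(C)C(C)(C)C)cc2Br)c1OCc1ccccc1
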